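You put 3 questions, but both flasks carry the same loading of initiator, so they reduce to how much free monomer each has converted by 80 min. If each initiator begins one chain, which the earlier runs do not show, the average length is that converted fraction divided by the loading. North-east holds more initiator per litre than west, so we have to reckon what that does to the converted fraction.

| setting | Friday's | Saturday's | west | north-east |
|---|---|---|---|---|
| free monomer | 10 mM | 10 mM | 10 mM | 30 mM |
| initiator | 0.34 mol% | 1 mol% | 0.5 mol% | 0.5 mol% |
| remark | run made earlier | run made earlier |  |  |
| time |  |  | 80 min | 80 min |

| run | time / min | monomer in chains / % |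
|---|---|---|
| Friday's | 0.833 | 1.3 |
| Friday's | 2.50 | 3.2 |
| Friday's | 5.00 | 5.8 |
| Friday's | 6.00 | 7.3 |
| Friday's | 10.0 | 9.7 |
| Friday's | 12.0 | 11.3 |
| Friday's | 15.0 | 13.0 |
| Saturday's | 1.33 | 5.4 |
| Saturday's | 2.00 | 7.1 |
| Saturday's | 3.00 | 9.8 |
| Saturday's | 5.00 | 13.0 |
| Saturday's | 6.00 | 14.7 |
| Saturday's | 10.0 | 19.3 |
| Saturday's | 15.0 | 23.1 |

(standard deviation of a reading: 0.3 percentage points)

- which of the two ends with the longer chains by the average number of monomer units in a chain (chains begun, living or dead) ("neither" if they lie within 10%) (west / north-east / neither)
- average number of monomer units in a chain (chains begun, living or dead) at the end, west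
- average number of monomer units in a chain (chains begun, living or dead) at the end, north-east

- the average divides the monomer in chains by the number of chains begun, living and dead together
- the earlier runs do not show the number of chains; that part of a forecast is a guess

Let x be ln(free monomer charged / free monomer left) and r its rise per minute. Saturday's run reads r = 0.0285 min⁻¹ around 2.17 min and 0.0115 min⁻¹ around 10.5 min. If living ends die in pairs (bimolecular termination), the reciprocal of their number climbs steadily, and 1/r climbs with it, at a slope that ignores the initiator charged. We call the inverse of that slope the reach A, the rise in x each time the clock grows by a factor e once the start is over: 0.161. Friday's run, with a third of the loading, reads 0.154.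

Running Saturday's line back to zero gives a starting rate of 0.0463 min⁻¹, so x = A ln(1 + bt), with b = 0.287 min⁻¹ there and scaled to the initiator concentration. West gets b = 0.144 min⁻¹, converts 33.4% and reaches length 66.8. North-east gets 0.431 min⁻¹, converts 43.7% and reaches 87.4, longer than west by more than the margin.

The forecast says north-east, with 65 (55 to 120) for west and 85 (70 to 165) for north-east, and warns: "This assumes one chain per initiator, which is a guess". The simulation gives north-east, with 66.2 for west and 86.5 for north-east.

    free monomer + initiator → spent initiator B (k = 0.210 M⁻¹ s⁻¹)
    free monomer + living end → monomer in chains + living end, rate k2*[living end]*[free monomer] (k = 7.50 M⁻¹ s⁻¹)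
    2 living end → dead end A (k = 25.0 M⁻¹ s⁻¹)
    free monomer + initiator → living end + monomer in chains (k = 6.80 M⁻¹ s⁻¹)

Neither flask has come to rest at 80.0 min. Initiator stands at 0% of its charge, yet west holds 0.00385 mM of living end and 67.9% of free monomer, north-east 0.00406 mM and 58.0%. Spent initiator B in west is 0.0150% against a loading of 0.5 mol% . With the reach, ten times the time takes west to 46.8% free monomer and north-east to 40.0%; the simulation holds 48.6% and 41.2% at 800 min. By then the average length has grown to 106 in west and 121 in north-east.

The earlier runs and the new flask are simulated with constants of no real substance, noise included.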